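In a one-step world, each substrate takes one unit of reagent, and the books close when substrate is gone. Here I suppose a two-step world, and the supposition is mine, not something the readings show: solid reagent, like a cosubstrate, is drawn once when substrate is lost and again when intermediate B becomes product.

| flask | substrate | solid reagent | capture agent | remark | time |
|---|---|---|---|---|---|
| Sunday's | 0.13 M | 1 equiv | 0.060 M | run made earlier |  |
| Tuesday's | 0.30 M | 1 equiv | 0.060 M | run made earlier |  |
| blue | 0.20 M | 1.00 equiv | 0.0600 M |  | 2.5 h |
| green | 0.20 M | 1.00 equiv | 0.0600 M |  | 8.0 h |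

| run | time / min | intermediate A / % | trapped intermediate / % | intermediate B / % | substrate / % | product / % |
|---|---|---|---|---|---|---|
| Sunday's | 15.0 | 1.2 | 0 | 0 | 99.7 | 0 |
| Sunday's | 30.0 | 1.0 | 0.2 | 2.0 | 96.3 | 0 |
| Sunday's | 50.0 | 2.3 | 0.5 | 4.7 | 92.1 | 1.2 |
| Sunday's | 60.0 | 1.5 | 0 | 6.5 | 90.6 | 0.3 |
| Sunday's | 80.0 | 2.9 | 1.6 | 11.2 | 84.7 | 1.2 |
| Sunday's | 90.0 | 3.2 | 1.3 | 13.7 | 81.3 | 1.5 |
| Tuesday's | 6.00 | 0 | 0.2 | 0.3 | 99.2 | 0.3 |
| Tuesday's | 20.0 | 0.3 | 0 | 1.1 | 97.9 | 0.4 |
| Tuesday's | 30.0 | 1.1 | 0 | 1.8 | 96.7 | 0 |
| Tuesday's | 50.0 | 2.3 | 0 | 4.0 | 93.5 | 0 |
| Tuesday's | 60.0 | 2.8 | 0 | 6.6 | 91.6 | 0 |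
| Tuesday's | 90.0 | 2.3 | 0.7 | 12.1 | 84.6 | 1.5 |

(each reading ± 0.5 percentage points)
- given per volume of solution although it is solid: solid reagent
- at the start none of the solid reagent is in solution
1. which of these there is most of at the end, counted by the substrate in it, blue (product / substrate / trapped intermediate / intermediate B / intermediate A)
2. which of these there is most of at the end, counted by the substrate in it, green (product / substrate / trapped intermediate / intermediate B / intermediate A)
3. the largest of these amounts at the end, in percent of the substrate charged, blue
4. the largest of these amounts at the end, in percent of the substrate charged, green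

Blue and green are charged at 1.00 equiv, and the earlier runs at 1 equiv, so on this ledger solid reagent is the limiting reagent. Take S as substrate left and Z as product, both in percent of the charge. The books then read:

charged solid reagent = substrate lost + product + undrawn part

undrawn part = S − Z

Sunday's last reading gives:

81.3% − 1.5% = 79.8%

Call this the reserve, R = S − Z, the part of the charge not yet drawn. A reserve below zero is impossible on this ledger, so on it product stays at or under substrate left. My own call is therefore that product does not come out on top in green.

The forecast differs on this point. For blue it gives substrate at 63%, within 54% to 72%. For green it gives product at 47%, within 37% to 65%, and says: “Product is slightly favoured, but this is an uncertain call”.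

Blue ends with substrate on top at 66.1%. Green ends with intermediate B on top at 42.6%, with substrate at 33.2% and product at 22.0%.

    intermediate A → intermediate B (k = 0.110 /min)
    partner + intermediate B ⇌ product (K = 21.0 /M, k = 0.0640 /M/min)
    substrate + partner ⇌ intermediate A (K = 210 /M, k = 0.0430 /M/min)
    solid reagent ⇌ partner, rate k4*(cs4 - [partner]) while solid is left; crystals form when [partner] > cs4 (solubility = 0.180 M, k = 0.0100 /min)
    capture agent + intermediate A → trapped intermediate (k = 0.0550 /M/min)

Green's reserve at its end is 11.2%, smaller than the 79.8% read on Sunday, and by this step alone, both ways together, partner + intermediate B and product relax in green at 8.00 h with a half-life of 1.16 h, shorter than the 8.0 h of the run. Green read at 30 h holds substrate 16.7% and product 12.7%, a reserve of 4.00%, and 4.0% of the charged solid reagent is still there, solid or dissolved.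

The readings were generated by integration with made-up constants, and the scatter is random.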